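**Retrosynthetic overview**

- The route rests on the oxocane O–C8–C9–C11–C12–C13–C14–C15 (labdane numbering) fused to the drimane decalin. Cutting C12–C13 (with C16) out of it leaves the six-membered ring O–C15–C14–C11–C9–C8, a δ-lactone with a ketone at C11, and C12=C13–C16–O is an allyl group.
- Key disconnection: C11–C12 and C13–C14 by [2+2] photocycloaddition of the enol double bond C11=C14 to the alkene C12=C13, then scission of C11–C14 (six- to eight-membered ring expansion).
- The alkene is hung on the enol oxygen as an allyl ether. An untethered monosubstituted alkene has no dependable regiochemistry, and the sense needed here puts the substituted carbon C13 on the α-carbon C14. The two-atom tether enforces the crossed mode and leaves only the face at C11 to decide C13.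
- Forward order of rings: decalin (from sclareolide) → six-membered β-keto lactone (step 6) → transient cyclobutane cage → oxocane (both step 8).
- Endgame: C11=O removed through its enol triflate, lactone C15=O reduced to CH2 (the C16 benzoate becomes a benzyl ether in the same operation), hydrogenolysis, acetylation.

Key step: step 8

Remark: carbinol and acetal centres that are erased later (C11 in 3, 4 and 8; C15 and the benzylic carbon in 20 and 21) are expected as mixtures and are left undefined in the SMILES. C16 carries a benzoate instead of the final acetate from step 8 to step 11, because an acetate would be enolised in step 9 and would end as an ethyl ether in step 12. C14 and C15 come from tert-butyl acetate; C12, C13 and C16 come from allyl alcohol.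

**Route**

Step 1
Reactants: 1 (+)-sclareolide
Product: 3 11-hydroxysclareolide (11-hydroxy-13,14,15,16-tetranorlabdan-12,8α-olide; C11 epimers), via potassium enolate of sclareolide 2 (not isolated)
Conditions: KN(SiMe3)2, THF, −78 °C; then 3-phenyl-2-(phenylsulfonyl)oxaziridine, −78 °C
Reagents that add atoms: 3-phenyl-2-(phenylsulfonyl)oxaziridine, O=S(=O)(N1OC1c1ccccc1)c1ccccc1
Why: Davis oxidation of the potassium lactone enolate should place a hydroxyl on C11, whose configuration does not matter because C11 becomes an aldehyde carbon in step 3.

Step 2
Reactants: 3 11-hydroxysclareolide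
Product: 4 13,14,15,16-tetranorlabdane-8α,11,12-triol
Conditions: LiAlH4, THF, 0 °C → rt
Reagents that add atoms: none
Why: Hydride reduction of the lactone to the primary alcohol should give the triol without touching any centre that is kept.

Step 3
Reactants: 4 13,14,15,16-tetranorlabdane-8α,11,12-triol
Product: 5 8α-hydroxydriman-11-al
Conditions: NaIO4, THF/H2O, rt
Reagents that add atoms: none
Why: Malaprade glycol cleavage of the 11,12-diol excises C12 as formaldehyde under neutral conditions, so the β-hydroxy aldehyde should neither dehydrate nor epimerise at C9.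

Step 4
Reactants: 5 8α-hydroxydriman-11-al; 6 tert-butyl acetate
Product: 8 tert-butyl 2-(8α,11-dihydroxydriman-11-yl)acetate, via lithium enolate of tert-butyl acetate 7 (not isolated)
Conditions: 6, LiN(iPr)2 (excess), THF, −78 °C; then 5, −78 °C; AcOH quench at −78 °C
Reagents that add atoms: none
Why: Aldol addition of the ester enolate to the hindered aldehyde at −78 °C should outrun retro-aldol opening of the lithium 8-alkoxide, and the uncontrolled C11 carbinol centre is removed by oxidation in step 5.

Step 5
Reactants: 8 tert-butyl 2-(8α,11-dihydroxydriman-11-yl)acetate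
Product: 9 tert-butyl 2-(8α-hydroxy-11-oxodriman-11-yl)acetate
Conditions: Dess–Martin periodinane, CH2Cl2, rt
Reagents that add atoms: none
Why: Dess–Martin oxidation converts the secondary C11 carbinol into the ketone under neutral conditions and cannot oxidise the tertiary 8-OH.

Step 6
Reactants: 9 tert-butyl 2-(8α-hydroxy-11-oxodriman-11-yl)acetate
Product: 11 lactone of (8α-hydroxy-11-oxodriman-11-yl)acetic acid (β-keto-δ-lactone; shown as enol; ring O–C8–C9–C11(OH)=C14–C15(=O)), via acylketene 10 (not isolated)
Conditions: toluene (dilute), 110 °C
Reagents that add atoms: none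
Why: Thermal loss of tert-butanol from the tert-butyl β-keto ester gives an acylketene (acylketene transacetoacetylation), which the tertiary 8α-OH should trap intramolecularly to close the six-membered lactone.

Step 7
Reactants: 11 β-keto-δ-lactone (enol); 12 allyl alcohol
Product: 13 11-O-allyl enol ether of 11 (ring O–C8–C9–C11(OCH2CH=CH2)=C14–C15(=O))
Conditions: PPh3, iPrO2C–N=N–CO2iPr, THF, 0 °C → rt
Reagents that add atoms: none
Why: Mitsunobu alkylation of the acidic vinylogous acid should take place on the enol oxygen at C11 (as with tetronic acids and 4-hydroxypyranones), giving the conjugated enol ether in which the ether oxygen is the former enol oxygen.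

Step 8
Reactants: 13 11-O-allyl enol ether
Product: 15 (13R)-16-benzoyloxy-11-oxolabdan-15,8α-olide, via crossed photoadduct 14 (not isolated)
Conditions: hν (254 nm, quartz), degassed MeCN, rt; then PhCO2H, Sc(OTf)3 (10 mol %), 4 Å MS, 0 °C → rt
Reagents that add atoms: benzoic acid, OC(=O)c1ccccc1
Why: Proposed new method: excitation of the β-alkoxy enoate of 13 should give a triplet whose β-carbon C11 bonds to the terminal alkene carbon C12 (1,5-closure through the two-atom O–C16 tether) and whose 1,4-biradical then joins C13 to C14, so that the crossed adduct 14 (a 2-oxabicyclo[2.1.1]hexane) has the ether donor on C11 and the lactone acceptor on C14 of one cyclobutane bond; Sc(OTf)3 on the lactone carbonyl should then break C11–C14 heterolytically with release of the cage strain to a five-membered oxocarbenium ion at C11 and the lactone enol, and benzoate should open that ion at C16 (directly, or by addition at C11 and acyl transfer) to leave the C11 ketone and the C16 benzoate. The closest known reactions are the crossed intramolecular [2+2] photocycloaddition of 3-allyloxy enones and allyl tetronates, the retro-aldol half of the de Mayo reaction and the Lewis-acid opening of alkoxy/ester donor–acceptor cyclobutanes; only the acidolytic capture, which turns the ether bridge into ketone plus ester without a free C16 hydroxyl ever meeting the lactone, is new. The four-membered ring closes by 5-exo radical attack and biradical recombination, and the eight-membered ring arises by expansion of the six-membered lactone (scission of the C11–C14 bond it shares with the cyclobutane) instead of by joining two chain ends. The one new centre that survives, C13, is decided by the face of C11 that C12 attacks: the two axial β-methyl groups on C8 and C10 (C17, C20) cover the upper face, so α-attack is expected, and the tether then forces C13 onto the α-face of C14 with C16 pointing back to the enol oxygen, which corresponds to 13R. The step needs regioselectivity (C11–C12/C13–C14, not C11–C13/C12–C14), which the tether secures because the straight mode would have to close an oxetane, and it needs the acid to spare the tertiary C8–O lactone bond, which a mild Lewis acid at 0 °C and the much faster strain-driven cage opening should allow.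

Step 9
Reactants: 15 (13R)-16-benzoyloxy-11-oxolabdan-15,8α-olide
Product: 17 16-benzoyloxy-11-(trifluoromethylsulfonyloxy)labd-11-en-15,8α-olide (ring-cis C11=C12; C13 arrangement as in 15), via potassium C12 enolate 16 (not isolated)
Conditions: KN(SiMe3)2 (1.1 equiv), THF, −78 °C; then N-(5-chloro-2-pyridyl)bis(trifluoromethanesulfonimide), −78 °C
Reagents that add atoms: N-(5-chloro-2-pyridyl)bis(trifluoromethanesulfonimide), O=S(=O)(N(c1ccc(Cl)cn1)S(=O)(=O)C(F)(F)F)C(F)(F)F
Why: Kinetic enolisation should occur at the unhindered C12 methylene (C9 is a methine between two quaternary carbons and the lactone α-protons are less acidic) and O-triflation of the enolate gives the enol triflate, the benzoate having no α-protons to interfere.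

Step 10
Reactants: 17 enol triflate
Product: 19 (13R)-16-benzoyloxylabdan-15,8α-olide, via labd-11-ene lactone 18 (not isolated)
Conditions: H2 (1 atm), PtO2, Li2CO3, EtOAc, rt
Reagents that add atoms: none
Why: Catalytic hydrogenolysis of the enol triflate followed by hydrogenation of the resulting cis-alkene (ketone-to-methylene reduction via the enol triflate) removes the C11 oxygen, while Li2CO3 takes up the triflic acid so that the tertiary lactone C–O bond is not ionised.

Step 11
Reactants: 19 (13R)-16-benzoyloxylabdan-15,8α-olide
Product: 21 (13R)-15-acetoxy-16-[acetoxy(phenyl)methoxy]-8α,15-epoxylabdane (mixture at both acetal carbons), via bis(aluminium hemiacetal) 20 (not isolated)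
Conditions: iBu2AlH (2.5 equiv), CH2Cl2, −78 °C; then pyridine, DMAP, Ac2O, −78 → −20 °C
Reagents that add atoms: acetic anhydride, CC(=O)OC(C)=O
Why: Reductive acetylation of esters: one hydride adds to each ester carbonyl at −78 °C and the aluminium hemiacetals are acetylated before they can collapse, so the eight-membered ring should stay closed.

Step 12
Reactants: 21 bis(α-acetoxy ether)
Product: 22 (13R)-16-benzyloxy-8α,15-epoxylabdane
Conditions: Et3SiH (excess), BF3·OEt2, CH2Cl2, −78 → −20 °C
Reagents that add atoms: none
Why: Ionic reduction: Lewis-acid ionisation of both α-acetoxy ethers to oxocarbenium ions and hydride transfer from the silane should give the oxocane CH2–O and, from the benzoate-derived acetal, the benzyl ether, the excess silane at low temperature trapping the ring oxocarbenium ion before it can shed the tertiary C8 cation.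

Step 13
Reactants: 22 (13R)-16-benzyloxy-8α,15-epoxylabdane
Product: 23 (13R)-8α,15-epoxylabdan-16-ol
Conditions: H2 (1 atm), Pd/C, EtOAc, rt
Reagents that add atoms: none
Why: Hydrogenolysis of the benzyl ether frees the primary alcohol, which is harmless now that no lactone is left for it to attack.

Step 14
Reactants: 23 (13R)-8α,15-epoxylabdan-16-ol
Product: 24 (13R)-8α,15-epoxylabdan-16-yl acetate (target)
Conditions: Ac2O, pyridine, DMAP (cat.), CH2Cl2, rt
Reagents that add atoms: acetic anhydride, CC(=O)OC(C)=O
Why: DMAP-catalysed acetylation of the unhindered primary alcohol should give the target without affecting the tertiary ether.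

**Compound list**

1 | (+)-sclareolide | C[C@@]12CC[C@H]3C(C)(C)CCC[C@]3(C)[C@H]1CC(=O)O2 | starting material
2 | potassium enolate of sclareolide | C[C@@]12CC[C@H]3C(C)(C)CCC[C@]3(C)[C@H]1C=C([O-])O2.[K+] | intermediate (not isolated)
3 | 11-hydroxysclareolide (C11 epimers) | C[C@@]12CC[C@H]3C(C)(C)CCC[C@]3(C)[C@H]1C(O)C(=O)O2 | intermediate
4 | 13,14,15,16-tetranorlabdane-8α,11,12-triol | C[C@@]1(O)CC[C@H]2C(C)(C)CCC[C@]2(C)[C@H]1C(O)CO | intermediate
5 | 8α-hydroxydriman-11-al | C[C@@]1(O)CC[C@H]2C(C)(C)CCC[C@]2(C)[C@H]1C=O | intermediate
6 | tert-butyl acetate | CC(=O)OC(C)(C)C | starting material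
7 | lithium enolate of tert-butyl acetate | C=C([O-])OC(C)(C)C.[Li+] | intermediate (not isolated)
8 | tert-butyl 2-(8α,11-dihydroxydriman-11-yl)acetate | C[C@@]1(O)CC[C@H]2C(C)(C)CCC[C@]2(C)[C@H]1C(O)CC(=O)OC(C)(C)C | intermediate
9 | tert-butyl 2-(8α-hydroxy-11-oxodriman-11-yl)acetate | C[C@@]1(O)CC[C@H]2C(C)(C)CCC[C@]2(C)[C@H]1C(=O)CC(=O)OC(C)(C)C | intermediate
10 | (8α-hydroxy-11-oxodriman-11-yl)ketene (acylketene) | C[C@@]1(O)CC[C@H]2C(C)(C)CCC[C@]2(C)[C@H]1C(=O)C=C=O | intermediate (not isolated)
11 | drimane-fused β-keto-δ-lactone, enol form (in equilibrium with the keto form) | C[C@@]12CC[C@H]3C(C)(C)CCC[C@]3(C)[C@H]1C(O)=CC(=O)O2 | intermediate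
12 | allyl alcohol | C=CCO | starting material
13 | 11-O-allyl enol ether of 11 | C[C@@]12CC[C@H]3C(C)(C)CCC[C@]3(C)[C@H]1C(OCC=C)=CC(=O)O2 | intermediate
14 | crossed photoadduct (2-oxabicyclo[2.1.1]hexane C11–O–C16–C13 with C12 and C14 as one-atom bridges, fused at C11–C14 to the δ-lactone; C12 and C13 on the α-face) | C[C@@]12CC[C@H]3C(C)(C)CCC[C@]3(C)[C@H]1[C@@]45C[C@@H](CO4)[C@@H]5C(=O)O2 | intermediate (not isolated)
15 | (13R)-16-benzoyloxy-11-oxolabdan-15,8α-olide | O=C(OC[C@H]1CC(=O)O[C@]2(C)CC[C@H]3C(C)(C)CCC[C@]3(C)[C@H]2C(=O)C1)c1ccccc1 | intermediate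
16 | potassium C12 enolate of 15 | O=C(OC[C@H]1CC(=O)O[C@]2(C)CC[C@H]3C(C)(C)CCC[C@]3(C)[C@H]2/C([O-])=C\1)c1ccccc1.[K+] | intermediate (not isolated)
17 | 16-benzoyloxy-11-(trifluoromethylsulfonyloxy)labd-11-en-15,8α-olide (ring-cis) | O=C(OC[C@H]1CC(=O)O[C@]2(C)CC[C@H]3C(C)(C)CCC[C@]3(C)[C@H]2/C(OS(=O)(=O)C(F)(F)F)=C\1)c1ccccc1 | intermediate
18 | 16-benzoyloxylabd-11-en-15,8α-olide (ring-cis) | O=C(OC[C@H]1CC(=O)O[C@]2(C)CC[C@H]3C(C)(C)CCC[C@]3(C)[C@H]2/C=C\1)c1ccccc1 | intermediate (not isolated)
19 | (13R)-16-benzoyloxylabdan-15,8α-olide | O=C(OC[C@H]1CC(=O)O[C@]2(C)CC[C@H]3C(C)(C)CCC[C@]3(C)[C@H]2CC1)c1ccccc1 | intermediate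
20 | bis(diisobutylaluminium hemiacetal) of 19 | CC(C)C[Al](CC(C)C)OC(OC[C@H]1CC(O[Al](CC(C)C)CC(C)C)O[C@]2(C)CC[C@H]3C(C)(C)CCC[C@]3(C)[C@H]2CC1)c1ccccc1 | intermediate (not isolated)
21 | (13R)-15-acetoxy-16-[acetoxy(phenyl)methoxy]-8α,15-epoxylabdane | CC(=O)OC(OC[C@H]1CC(OC(C)=O)O[C@]2(C)CC[C@H]3C(C)(C)CCC[C@]3(C)[C@H]2CC1)c1ccccc1 | intermediate
22 | (13R)-16-benzyloxy-8α,15-epoxylabdane | C(OC[C@H]1CCO[C@]2(C)CC[C@H]3C(C)(C)CCC[C@]3(C)[C@H]2CC1)c1ccccc1 | intermediate
23 | (13R)-8α,15-epoxylabdan-16-ol | OC[C@H]1CCO[C@]2(C)CC[C@H]3C(C)(C)CCC[C@]3(C)[C@H]2CC1 | intermediate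
24 | (13R)-8α,15-epoxylabdan-16-yl acetate | CC(=O)OC[C@H]1CCO[C@]2(C)CC[C@H]3C(C)(C)CCC[C@]3(C)[C@H]2CC1 | target

**Step count**

Total steps: 14. Longest linear sequence: 14 steps, from 1 to 24.

**Steps most likely to fail**

1. Step 8 (proposed new method). The alkene may add to the wrong face of C11, giving the C13 epimer. In the acid stage the oxocarbenium ion may be captured at C11 only and hydrolysed on work-up; that would free the C16 hydroxyl, which can translactonise onto C15. The tertiary C8–O bond may also ionise instead of the cage opening. Fallback with known chemistry, the untethered de Mayo reaction: it sets out from 11, which is irradiated (254 nm, MeCN) with an excess of allyl benzoate (C=CCOC(=O)c1ccccc1). The enol adds the alkene to give the cyclobutanol photoadduct F1, which opens spontaneously by retro-aldol cleavage of C11–C14, and the C16 oxygen arrives already as its benzoate. Regio- and C13-isomers are expected and would be separated by chromatography; the fallback comes back to the route at 15.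

2. Step 12. The oxocarbenium ion at C15 carries a tertiary alkyl group on oxygen and may lose the C8 cation (ring cleavage) before hydride transfer. Ring opening and over-reduction of the aluminium hemiacetal in step 11 would have the same consequence. Fallback without a cation at C15: it sets out from 19, which is thionated at both ester carbonyls with Lawesson's reagent (toluene, 110 °C) to the thionolactone thionobenzoate F2. Desulfurisation with Raney Ni (EtOH, rt) then reduces both C=S groups to CH2, and the fallback comes back to the route at 22.

3. Step 7. The ambident enolate of 11 may be alkylated at C14 or at the lactone oxygen on C15 instead of the C11 oxygen. Fallback that fixes the site by addition–elimination: it sets out from 11, which with (COCl)2 and catalytic DMF in CH2Cl2 gives the vinylogous acid chloride F3. Sodium allyloxide (allyl alcohol, NaH, THF, 0 °C) then replaces chloride at C11, and the fallback comes back to the route at 13.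

**Further compounds**

F1 | step 8 | cyclobutanol photoadduct of 11 and allyl benzoate (C12 and C13 on the α-face, CH2OBz exo) | C[C@@]12CC[C@H]3C(C)(C)CCC[C@]3(C)[C@H]1[C@]4(O)C[C@@H](COC(=O)c5ccccc5)[C@@H]4C(=O)O2
F2 | step 12 | (13R)-16-(thiobenzoyloxy)labdane-15,8α-thionolactone | S=C(OC[C@H]1CC(=S)O[C@]2(C)CC[C@H]3C(C)(C)CCC[C@]3(C)[C@H]2CC1)c1ccccc1
F3 | step 7 | 11-chloro enoate lactone (vinylogous acid chloride of 11) | C[C@@]12CC[C@H]3C(C)(C)CCC[C@]3(C)[C@H]1C(Cl)=CC(=O)O2
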